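The easy step is a subtraction: each amount of substrate that goes takes an equal amount of partner and makes an equal amount of target, so target made is charge minus reading.

| flask | substrate | partner | catalyst | time |
|---|---|---|---|---|
| south-east | 0.250 M | 0.375 M | 5.00 × 10⁻⁴ M |  |
| south | 0.150 M | 0.275 M | 5.00 × 10⁻⁴ M |  |
| north-west | 0.250 M | 1.10 M | 5.00 × 10⁻⁴ M |  |
| west | 0.750 M | 0.375 M | 5.00 × 10⁻⁴ M |  |
| north | 0.0830 M | 0.120 M | 5.00 × 10⁻⁴ M | 35 min |

- south-east run (time / min: [substrate] / M): 1.4: 0.2242; 2.4: 0.2069; 4.1: 0.1745; 7.0: 0.1420; 12: 0.1126; 20: 0.0866; 35: 0.0665
- south run (time / min: [substrate] / M): 1.4: 0.1339; 2.4: 0.1201; 4.1: 0.1075; 7.0: 0.0925; 12: 0.0671; 20: 0.0539; 35: 0.0408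
- north-west run (time / min: [substrate] / M): 1.4: 0.1697; 2.4: 0.1161; 4.1: 0.0627; 7.0: 0.0163; 12: 0.0022; 20: 0.0046; 35: 0.0050
- west run (time / min: [substrate] / M): 1.4: 0.7106; 2.4: 0.6838; 4.1: 0.6436; 7.0: 0.5825; 12: 0.5353; 20: 0.5046; 35: 0.5018

(standard deviation of a reading: 0.002 M)

1. the power of [partner] that the first rate follows, about the charge of the south-east run; measure it at two percent of substrate made into target
2. the power of [substrate] that the first rate follows, about the charge of the south-east run; measure it at two percent of substrate made into target (one fixed amount of target, the same in the runs compared)
3. the south run starts with 0.100 M less of substrate and of partner than the south-east run, and with no target. Compared where both hold the same amount of substrate, once fifteen percent of what the south run was charged with has turned into target, is the south run faster, slower or alike (within a tenth)?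
4. substrate in the north run at 35 min, as a share of the substrate charged

- Overall: substrate + partner -> target, with catalyst as catalyst.
- Constant volume, constant temperature.
- The analysis sees a species whether free or bound.
- "The second partner" is partner.
- An order is taken over about fifteen percent of the charge, up and down.

By 35 min the west run has made 0.248 M of target, less than the 0.375 M of partner charged, yet its substrate reads 0.5046 M at 20 min and 0.5018 M at 35 min. So I suppose that partner has a second way out, one that needs no substrate.

I fold each run into one number, the split (a selectivity factor for partner). In the south run, the lowest substrate charge among the runs so far, it is target made, 0.109 M, over partner not made into target by 35 min: 0.659. A split of one means that by then as much partner has become target as has not. The way to target should pull harder with more substrate, so I replace the falling curve by its mean, the average of charge and last reading, here 0.0954 M. I take the split as proportional to that mean, which gives 6.90 M⁻¹.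

Is one number enough? For the south-east run it predicts 1.09 against 0.958 read, a little high. For the west run it predicts 4.32 against 1.96, which is too high. So I trust it at low substrate, and the north run is charged below the south run.

For the north run I guess a mean of 0.7 of the charge, 0.0581 M. That gives a split of 0.401 and 0.0344 M of target. The corrected mean, 0.0658 M, gives a split of 0.454 and 0.0375 M of target, so I expect 54.8% of the substrate to stay.

The forecast, holding that “Something is dying, either catalyst or partner”, gives orders of 1 in partner and 0.45 in substrate, faster for the south run, and 53% for the north run, 1.8 percentage points below my figure.

The flask gives orders of 1.0 and 0.35, a south run that is faster at 1.4 times the south-east rate, and 53.0% in the north run.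

    catalyst + substrate ⇌ catalyst-substrate complex, settled at all times (8.260 M⁻¹)
    catalyst-substrate complex + partner → target + catalyst (168.6 M⁻¹ min⁻¹)
    partner → lost reagent (0.05532 min⁻¹)
    substrate + partner + target → 2 target (0.6420 M⁻² min⁻¹)

That 53.0% means 0.0390 M of target in the north run and a split of 0.482, against my 0.454 and the south run's 0.659. Substrate in the north run stays at 53.0% instead of 22.9% because partner turns into lost reagent. The same subtraction for the north run without that step gives 0.0640 M of target, and the split stands at 1.14.

Readings and results come from a simulation on assumed constants; noise was put on by code.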